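The amounts in these flasks differ in two charges, and the readings settle within minutes.

in all of them: starting material 0.080 M
- alpha: first nucleophile 0.058 M; second nucleophile 0.080 M; run made earlier
- epsilon: first nucleophile 0.10 M; second nucleophile 0.080 M; run made earlier
- beta: first nucleophile 0.13 M; second nucleophile 0.080 M; run made earlier
- zeta: first nucleophile 0.080 M; second nucleophile 0.054 M; run made earlier
- Thursday's: first nucleophile 0.120 M; second nucleophile 0.0200 M; time 1.0 h
- Friday's: first nucleophile 0.0800 M; second nucleophile 0.0800 M; time 1.0 h

- alpha (time / min: target / %): 6.00: 22.3; 12.0: 22.9; 20.0: 21.6; 25.0: 21.8; 30.0: 23.4
- epsilon (time / min: target / %): 2.50: 31.5; 5.00: 29.9; 8.00: 30.7; 15.0: 31.1; 30.0: 32.5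
- beta (time / min: target / %): 2.50: 34.9; 5.00: 35.8; 8.00: 35.8; 15.0: 37.0; 30.0: 36.2
- zeta (time / min: target / %): 6.00: 38.5; 12.0: 40.5; 20.0: 39.4; 25.0: 40.2; 30.0: 39.6

(standard deviation of a reading: 1 percentage point)



- which of the two ends with the higher amount of target, in percent of the starting material charged ("neither" if they lie within 2 percentage points) (Thursday's / Friday's / neither)
- target at the end, in percent of the starting material charged, Thursday's
- target at the end, in percent of the starting material charged, Friday's

I compared Friday's with the zeta run, which looks nearly the same: its first nucleophile charge is equal, and its second is lower. Zeta's target averaged 39.6%. Its second nucleophile covered 67.5% of the starting material, so I reckoned that the target took the remainder plus its own share. Friday's second nucleophile covers 100%, so on that reckoning Friday's has no such remainder.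

To measure the share, I used s, the selectivity factor: the logarithm of the fraction of first nucleophile left over the logarithm of the fraction of second left. I assumed that each nucleophile is consumed one to one and that the target and its rival take up the starting material. The epsilon run averaged 31.1%, which gave s as 0.246, a reading with its scatter. The zero of this scale is s equal to one, where equal charges split in half. On those assumptions, in Friday's the fraction of second left equals the target fraction, so my equation makes the target fraction one minus itself raised to the power s.

The forecast said Thursday's, with 76% for Thursday's and 27% for Friday's, holding that “the starting material is used up and the target is stable”. I put its Friday's value into my equation, and that returned 27.5%. Thursday's second nucleophile covers a quarter of the starting material, so I also expected Thursday's to lead.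

The flask gave Thursday's: 72.7% for Thursday's and 28.0% for Friday's.

    starting material → intermediate (k = 5.50 min⁻¹)
    first nucleophile + intermediate → target (k = 5300 L mol⁻¹ min⁻¹)
    second nucleophile + intermediate → other capture product (k = 19000 L mol⁻¹ min⁻¹)
    intermediate → solvolysis product (k = 16.0 min⁻¹)
    starting material ⇌ dormant form (K = 20.0, k = 0.260 min⁻¹)
    2 second nucleophile → self-condensation product (k = 0.250 L mol⁻¹ min⁻¹)

Thursday's led mainly through its smaller charge of second nucleophile: with that difference taken away, its target fell from 72.7% to 35.5%. In Thursday's, 8.8% of the second was left, and raising that to the power 0.246 gave 55.0% of the first left, while the flask kept 52%. The neighbour, Friday's recipe with 0.032 M of second nucleophile, kept 4.7% of it, so s gave 47.1% of the first left. That neighbour kept 43% and ended with 56.7% of target.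

The data are calculated for an exercise, noise included.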